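Ring B (the dihydro-γ-pyranone; pyrano[3,4-b]pyran numbering) is opened at three bonds around its ketone carbon: C4a–C4, C4–C3 and O1–C2. The feature exploited is that C4 lies between ring-fusion carbon C4a and the C3 methylene, while ring oxygen O1 sits on the adjacent fusion carbon C8a. C4 can thus be carbon monoxide, C3 and C2 the alkyne carbons of 1-nonyne, and O1 the enol oxygen of lactone ring A. One palladium-catalysed carbonylative annulation joins an acetate-locked 4-iodo-3-hydroxy-5,6-dihydropyranone, CO and 1-nonyne into the bicyclic γ-pyrone. C6 comes from (S)-1,2-epoxydodecane; C2 is set last by ligand-controlled copper hydride reduction.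

Key step: step 6

Assumption: the supplied structures are consistent (C6 is S throughout, the target is 2R,6S); (S)-1,2-epoxydodecane is bought as the single enantiomer; which antipode of the bisphosphine delivers 2R in step 7 must be fixed in the first run, the route being written with the S ligand and its antipode as the drop-in replacement.

Step 1
Reactants: 1 (S)-1,2-epoxydodecane; 2 ethyl propiolate
Product: 3 ethyl (S)-5-hydroxypentadec-2-ynoate
Conditions: 2, n-BuLi, THF, −78 °C; BF3·OEt2; then 1, −78 °C; H2O quench
Reagents that add atoms: none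
Why: Yamaguchi–Hirao alkynylation, in which the BF3-activated terminal epoxide is opened by lithium ethyl propiolate in an SN2 attack at the unsubstituted CH2, so the oxygen-bearing stereocentre of 1 is not touched and becomes the (S)-carbinol that ends as C6.

Step 2
Reactants: 3 ethyl (S)-5-hydroxypentadec-2-ynoate
Product: 5 (S)-6-decyl-5,6-dihydro-2H-pyran-2-one, via Z-hydroxy enoate 4 (not isolated)
Conditions: H2 (1 atm), Pd/CaCO3 poisoned with Pb(OAc)2 (Lindlar catalyst), quinoline, EtOAc, rt; filter; TsOH·H2O (cat.), PhMe, 60 °C
Reagents that add atoms: none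
Why: Lindlar semihydrogenation should stop at the cis enoate, whose geometry holds the hydroxyl next to the ester so that acid-catalysed lactonisation closes ring A without involving the stereocentre.

Step 3
Reactants: 5 (S)-6-decyl-5,6-dihydro-2H-pyran-2-one
Product: 6 (3S,4S,6S)-6-decyl-3,4-dihydroxytetrahydro-2H-pyran-2-one
Conditions: OsO4 (2 mol%), NMO, acetone/H2O, rt; aq. Na2SO3
Reagents that add atoms: N-methylmorpholine N-oxide, C[N+]1([O-])CCOCC1 (oxygen passed on through catalytic osmium tetroxide, O=[Os](=O)(=O)=O); water, O
Why: Catalytic OsO4/NMO cis-dihydroxylation adds both oxygens to one face of the ring alkene, expected anti to the decyl group, and since both new carbinol centres are erased in step 4 their diastereomer ratio does not matter.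

Step 4
Reactants: 6 (3S,4S,6S)-6-decyl-3,4-dihydroxytetrahydro-2H-pyran-2-one
Product: 9 (S)-6-decyl-3-hydroxy-5,6-dihydro-2H-pyran-2-one, via bis(trifluoroacetate) 7 (not isolated), via enol trifluoroacetate 8 (not isolated)
Conditions: (CF3CO)2O, Et3N, CH2Cl2, −20 → 0 °C; then MeOH, 0 °C → rt
Reagents that add atoms: none
Why: Acylation followed by E1cB β-elimination, the dehydration known for O-acylated aldonolactones: Et3N removes the C3–H next to the lactone carbonyl, the C4 trifluoroacetate leaves, and methanol cleaves the labile enol trifluoroacetate to the conjugated enol form of the α-keto lactone.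

Step 5
Reactants: 9 (S)-6-decyl-3-hydroxy-5,6-dihydro-2H-pyran-2-one
Product: 11 (S)-6-decyl-4-iodo-2-oxo-5,6-dihydro-2H-pyran-3-yl acetate, via free iodo-enol 10 (not isolated)
Conditions: NIS, CH2Cl2, 0 °C, dark; then Ac2O, pyridine, DMAP (cat.), 0 °C → rt
Reagents that add atoms: N-iodosuccinimide, O=C1CCC(=O)N1I; acetic anhydride, CC(=O)OC(C)=O
Why: Electrophilic iodination of an enolised 1,2-dicarbonyl compound, whose only nucleophilic carbon is C4, followed by O-acetylation of the acidic enol, which locks the enol tautomer, keeps iodine on an sp2 carbon and removes a chelating enolate that could bind palladium.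

Step 6
Reactants: 11 (S)-6-decyl-4-iodo-2-oxo-5,6-dihydro-2H-pyran-3-yl acetate; 12 1-nonyne; 13 carbon monoxide
Product: 16 (S)-6-decyl-2-heptyl-5,6-dihydro-4H,8H-pyrano[3,4-b]pyran-4,8-dione, via ynone acetate 14 (not isolated), via hydroxy enaminone 15 (not isolated)
Conditions: PdCl2(PPh3)2 (5 mol%), CO (5 bar), Et3N, THF, 40 °C, no copper salt; vent; then Et2NH (3 equiv), rt → 45 °C
Reagents that add atoms: none
Why: Zerovalent palladium formed in situ from PdCl2(PPh3)2 inserts into the C4–I bond of 11, CO inserts to give the acylpalladium species, and base-assisted alkynylation by 12 with reductive elimination should deliver ynone 14, a copper-free carbonylative Sonogashira coupling. Et2NH added afterwards adds to the ynone and cleaves the enol acetate, giving hydroxy enaminone 15, whose enol oxygen attacks the amine-bearing carbon and expels Et2NH. The closest known reactions are the carbonylative annulation of 2-iodophenols or their acetates with terminal alkynes to chromones and the closure of enolised alkynyl 1,3-diketones to γ-pyrones; here the same 1,2-relation of iodide and oxygen sits on a cyclic enol. Ring B closes in the 6-endo mode by addition–elimination (O1–C2 bond), and no stereocentre is formed, C6 being a non-acidic spectator. CO insertion must precede alkynylation, which the absence of copper and a few bar of CO favour, and 6-endo must beat 5-exo closure, which the amine relay secures because the enaminone is electrophilic only at its distal carbon and the oxygen stays acetylated while palladium is active. The acetate also prevents the keto tautomer and loss of HI.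

Step 7
Reactants: 16 (S)-6-decyl-2-heptyl-5,6-dihydro-4H,8H-pyrano[3,4-b]pyran-4,8-dione
Product: 17 (2R,6S)-6-decyl-2-heptyl-2,3,5,6-tetrahydro-4H,8H-pyrano[3,4-b]pyran-4,8-dione
Conditions: Cu(OAc)2·H2O (5 mol%), (S)-DTBM-SEGPHOS (5.5 mol%), (EtO)2MeSiH, t-BuOH, PhMe, 0 °C
Reagents that add atoms: none
Why: Asymmetric copper hydride 1,4-reduction as used for 2-substituted chromones and β,β-disubstituted enones: hydride should go to C2 because the other enone β-carbon (C8a) is fully substituted, the face is chosen by the ligand since C6 is too remote to matter, and t-BuOH protonates the copper enolate at once so that reversible ring opening cannot erode C2.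

Compound list
1 | (S)-1,2-epoxydodecane [(S)-2-decyloxirane] | CCCCCCCCCC[C@H]1CO1 | starting material
2 | ethyl propiolate | C#CC(=O)OCC | starting material
3 | ethyl (S)-5-hydroxypentadec-2-ynoate | CCCCCCCCCC[C@H](O)CC#CC(=O)OCC | intermediate
4 | ethyl (S,Z)-5-hydroxypentadec-2-enoate | CCCCCCCCCC[C@H](O)C/C=C\C(=O)OCC | intermediate (not isolated)
5 | (S)-6-decyl-5,6-dihydro-2H-pyran-2-one | CCCCCCCCCC[C@H]1CC=CC(=O)O1 | intermediate
6 | (3S,4S,6S)-6-decyl-3,4-dihydroxytetrahydro-2H-pyran-2-one (cis-diol anti to decyl) | CCCCCCCCCC[C@H]1C[C@H](O)[C@H](O)C(=O)O1 | intermediate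
7 | (3S,4S,6S)-6-decyl-2-oxotetrahydro-2H-pyran-3,4-diyl bis(trifluoroacetate) | CCCCCCCCCC[C@H]1C[C@H](OC(=O)C(F)(F)F)[C@H](OC(=O)C(F)(F)F)C(=O)O1 | intermediate (not isolated)
8 | (S)-6-decyl-2-oxo-5,6-dihydro-2H-pyran-3-yl trifluoroacetate | CCCCCCCCCC[C@H]1CC=C(OC(=O)C(F)(F)F)C(=O)O1 | intermediate (not isolated)
9 | (S)-6-decyl-3-hydroxy-5,6-dihydro-2H-pyran-2-one | CCCCCCCCCC[C@H]1CC=C(O)C(=O)O1 | intermediate
10 | (S)-6-decyl-3-hydroxy-4-iodo-5,6-dihydro-2H-pyran-2-one | CCCCCCCCCC[C@H]1CC(I)=C(O)C(=O)O1 | intermediate (not isolated)
11 | (S)-6-decyl-4-iodo-2-oxo-5,6-dihydro-2H-pyran-3-yl acetate | CCCCCCCCCC[C@H]1CC(I)=C(OC(C)=O)C(=O)O1 | intermediate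
12 | 1-nonyne | CCCCCCCC#C | starting material
13 | carbon monoxide | [C-]#[O+] | starting material
14 | (S)-6-decyl-4-(dec-2-ynoyl)-2-oxo-5,6-dihydro-2H-pyran-3-yl acetate | CCCCCCCCCC[C@H]1CC(C(=O)C#CCCCCCCC)=C(OC(C)=O)C(=O)O1 | intermediate (not isolated)
15 | (S)-6-decyl-4-[(E)-3-(diethylamino)dec-2-enoyl]-3-hydroxy-5,6-dihydro-2H-pyran-2-one | CCCCCCCCCC[C@H]1CC(C(=O)/C=C(\CCCCCCC)N(CC)CC)=C(O)C(=O)O1 | intermediate (not isolated)
16 | (S)-6-decyl-2-heptyl-5,6-dihydro-4H,8H-pyrano[3,4-b]pyran-4,8-dione | CCCCCCCCCC[C@H]1CC2=C(OC(CCCCCCC)=CC2=O)C(=O)O1 | intermediate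
17 | (2R,6S)-6-decyl-2-heptyl-2,3,5,6-tetrahydro-4H,8H-pyrano[3,4-b]pyran-4,8-dione | CCCCCCCCCC[C@H]1CC2=C(O[C@H](CCCCCCC)CC2=O)C(=O)O1 | target

Total step count: 7. Longest linear sequence: 7 steps (1 → 17).

Steps most likely to fail

Step 6. Alkynylation may outrun CO insertion (direct coupling to an enyne), the amine may attack the iodide-bearing carbon or the lactone, or the relay may stall at the enaminone. The fallback separates the events and keeps amine out of the palladium stage. It sets out from 11 and 12: 12 is converted (n-BuLi, THF, −78 °C; Bu3SnCl) into tributyl(non-1-yn-1-yl)stannane F1. F1 is joined to 11 under CO (Pd(PPh3)4, THF, 50 °C) in a base-free carbonylative Stille coupling. The fallback comes back to the route at ynone 14, which is isolated and cyclised in a second flask with Et2NH to 16.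

Step 7. Facial selectivity at C2 may be poor, the ketone may be reduced 1,2, or C2 may erode through reversible ring opening of the enolate. The fallback gives up catalyst control and sets out from 16. Non-selective conjugate reduction with [(Ph3P)CuH]6 and t-BuOH in THF should give 17 together with its C2 epimer, (2S,6S)-6-decyl-2-heptyl-2,3,5,6-tetrahydro-4H,8H-pyrano[3,4-b]pyran-4,8-dione F2. The two are diastereomers and are separated by preparative HPLC, which is where the fallback comes back at 17. F2 is returned to 16 by dehydrogenation (DDQ, dioxane, heat) and recycled.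

Step 4. β-Elimination of the bis-ester may be incomplete, or the lactone may open during the methanol quench. The fallback changes the way oxygen reaches C3 and sets out from 5. Mukaiyama hydration (Mn(dpm)3 cat., PhSiH3, O2, i-PrOH/CH2Cl2, 0 °C; then P(OEt)3) transfers a hydrogen atom to C4 and traps the C3 radical with oxygen. This gives (6S)-6-decyl-3-hydroxytetrahydro-2H-pyran-2-one F3 as a C3-epimer mixture. Dess–Martin oxidation (CH2Cl2, rt) then gives the α-keto lactone, which enolises, and the fallback comes back to the route at 9.

Further compounds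
F1 | step 6 | tributyl(non-1-yn-1-yl)stannane | CCCCCCCC#C[Sn](CCCC)(CCCC)CCCC
F2 | step 7 | (2S,6S)-6-decyl-2-heptyl-2,3,5,6-tetrahydro-4H,8H-pyrano[3,4-b]pyran-4,8-dione | CCCCCCCCCC[C@H]1CC2=C(O[C@@H](CCCCCCC)CC2=O)C(=O)O1
F3 | step 4 | (6S)-6-decyl-3-hydroxytetrahydro-2H-pyran-2-one (C3 epimer mixture) | CCCCCCCCCC[C@H]1CCC(O)C(=O)O1
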